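**Plan**

- The target is an achiral depside. Ring A (carboxyl on C1, oxygens on C2 and C4, pentyl on C6) is a resorcylate whose ring carbons C1–C6 and carboxyl carbon correspond to C2–C7 and C1 of a 3,5,7-trioxododecanoyl chain. That chain can be carried as the ester on O3 of ring B, so ring A can be grown by an aldol aromatisation.
- Retrosynthesis: remove the three benzyl groups and the two ring A O-methyl bonds, cut the ring A C1–C6 bond (aldol), then cut the ester bond between ring B O3 and chain C1 (acylketene plus phenol).
- The chain is cut at C4–C5 and C6–C7, giving 2,2,6-trimethyl-4H-1,3-dioxin-4-one, acetyl chloride and the Weinreb amide of hexanoic acid.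
- Ring B comes from 5-propylresorcinol: the O3 oxygen is added by lithiation, borylation and oxidation between the two ethers, and the carboxyl by bromination, bromine–lithium exchange and benzyl chloroformate.
- Forward: phenol 10 (steps 1–6) and diketo-dioxinone 18 (steps 7–9) are joined by ketene capture (step 10), ring A is closed on the ester (step 11), then methylation and hydrogenolysis follow (steps 12–13).
- Stereochemistry: the target has no stereocentre; the only sp3 centres on the way (carbinol 21) disappear on aromatisation.

Key step: step 11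

Remark: because the molecule has no stereogenic element, "single enantiomer" is taken to mean the one achiral constitution drawn. LDA and LiHMDS are taken as commercial solutions.

**Route**

Step 1
Reactants: 1 5-propylbenzene-1,3-diol (5-propylresorcinol)
Product: 2 1,3-bis(benzyloxy)-5-propylbenzene
Conditions: BnBr (2.2 equiv), K2CO3, DMF, rt
Reagents that add atoms: benzyl bromide, BrCc1ccccc1
Why: Williamson etherification of both phenols should proceed cleanly with carbonate in a dipolar aprotic solvent.

Step 2
Reactants: 2 1,3-bis(benzyloxy)-5-propylbenzene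
Product: 5 2,6-bis(benzyloxy)-4-propylphenol, via [2,6-bis(benzyloxy)-4-propylphenyl]lithium 3 (not isolated), via lithium aryltrimethoxyborate 4 (not isolated)
Conditions: n-BuLi (1.2 equiv), THF, 0 °C to rt; B(OMe)3, −78 °C to rt; AcOH, 30% H2O2, 0 °C to rt
Reagents that add atoms: hydrogen peroxide, OO
Why: Directed ortho-metalation should occur at the one ring position flanked by two coordinating ether oxygens, and borylation followed by peroxide oxidation of the aryl–boron bond should deliver the phenol at that carbon.

Step 3
Reactants: 5 2,6-bis(benzyloxy)-4-propylphenol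
Product: 6 1,3-bis(benzyloxy)-2-(methoxymethoxy)-5-propylbenzene
Conditions: NaH, MOMCl, DMF, 0 °C to rt
Reagents that add atoms: chloromethyl methyl ether, COCCl
Why: O-alkylation of the sodium phenoxide with the small, reactive chloromethyl ether (MOM protection) should tolerate the two flanking benzyloxy groups and keeps the oxidation-prone phenol masked during the next two steps.

Step 4
Reactants: 6 1,3-bis(benzyloxy)-2-(methoxymethoxy)-5-propylbenzene
Product: 7 1,3-bis(benzyloxy)-4-bromo-2-(methoxymethoxy)-5-propylbenzene
Conditions: NBS (1.0 equiv), DMF, 0 °C to rt, dark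
Reagents that add atoms: N-bromosuccinimide, O=C1CCC(=O)N1Br
Why: Electrophilic aromatic bromination can only go to the two equivalent free positions, each ortho to one benzyloxy group and para to the other, and the first bromine deactivates the ring against a second.

Step 5
Reactants: 7 1,3-bis(benzyloxy)-4-bromo-2-(methoxymethoxy)-5-propylbenzene
Product: 9 benzyl 2,4-bis(benzyloxy)-3-(methoxymethoxy)-6-propylbenzoate, via [2,4-bis(benzyloxy)-3-(methoxymethoxy)-6-propylphenyl]lithium 8 (not isolated)
Conditions: n-BuLi (1.05 equiv), THF, −78 °C; then added to BnOCOCl (2 equiv), THF, −78 °C to rt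
Reagents that add atoms: benzyl chloroformate, O=C(Cl)OCc1ccccc1
Why: Bromine–lithium exchange at −78 °C is faster than any deprotonation, and acylation of the aryllithium by inverse addition to excess chloroformate should stop at the ester because the product is a di-ortho-substituted benzoate.

Step 6
Reactants: 9 benzyl 2,4-bis(benzyloxy)-3-(methoxymethoxy)-6-propylbenzoate
Product: 10 benzyl 2,4-bis(benzyloxy)-3-hydroxy-6-propylbenzoate
Conditions: conc. HCl (cat.), MeOH–THF, 45 °C
Reagents that add atoms: none
Why: Acid-catalysed acetal cleavage (transacetalisation to methanol) should free the phenol, while the benzyl ethers and the hindered benzyl benzoate resist these conditions.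

Step 7
Reactants: 11 hexanoyl chloride
Product: 12 N-methoxy-N-methylhexanamide
Conditions: MeNH(OMe)·HCl, Et3N (2.2 equiv), CH2Cl2, 0 °C to rt
Reagents that add atoms: N,O-dimethylhydroxylamine hydrochloride, CNOC.Cl
Why: N-acylation of the hydroxylamine by the acid chloride (Weinreb amide formation) is a routine Schotten–Baumann-type amidation.

Step 8
Reactants: 13 2,2,6-trimethyl-4H-1,3-dioxin-4-one; 14 acetyl chloride
Product: 16 2,2-dimethyl-6-(2-oxopropyl)-4H-1,3-dioxin-4-one, via lithium dienolate 15 (not isolated)
Conditions: LiHMDS, THF, −78 °C; AcCl (0.5 equiv relative to dienolate), −78 °C; 1 M HCl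
Reagents that add atoms: none
Why: Deprotonation of the 6-methyl group gives the vinylogous ester enolate, which should undergo C-acylation at the γ carbon (vinylogous Claisen-type acylation); half an equivalent of chloride is used because the more acidic product consumes a second equivalent of dienolate.

Step 9
Reactants: 16 2,2-dimethyl-6-(2-oxopropyl)-4H-1,3-dioxin-4-one; 12 N-methoxy-N-methylhexanamide
Product: 18 6-(2,4-dioxononyl)-2,2-dimethyl-4H-1,3-dioxin-4-one, via dilithium dianion 17 (not isolated)
Conditions: LDA (2.2 equiv), THF, −78 to −40 °C; 12, −78 to −20 °C; aq. HCl quench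
Reagents that add atoms: none
Why: The 1,3-dicarbonyl-type dianion should react at its terminal, most basic carbon with the Weinreb amide (Claisen-type dianion acylation), and the chelated tetrahedral intermediate prevents over-addition until work-up.

Step 10
Reactants: 18 6-(2,4-dioxononyl)-2,2-dimethyl-4H-1,3-dioxin-4-one; 10 benzyl 2,4-bis(benzyloxy)-3-hydroxy-6-propylbenzoate
Product: 20 benzyl 2,4-bis(benzyloxy)-6-propyl-3-[(3,5,7-trioxododecanoyl)oxy]benzoate, via acylketene 19 (not isolated)
Conditions: 18 (1.5 equiv) added slowly to 10, toluene, 4 Å MS, 110 °C; evaporated and used without chromatography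
Reagents that add atoms: none
Why: Thermal retro-hetero-Diels–Alder fragmentation of the dioxinone releases acetone and an acylketene, which should add the phenol O–H to give the aryl β-keto ester (acylketene trapping), so the hindered depside ester is made without acylating the phenol with a 2,6-disubstituted benzoic acid.

Step 11
Reactants: 20 benzyl 2,4-bis(benzyloxy)-6-propyl-3-[(3,5,7-trioxododecanoyl)oxy]benzoate
Product: 22 benzyl 2,4-bis(benzyloxy)-3-[(2,4-dihydroxy-6-pentylbenzoyl)oxy]-6-propylbenzoate, via aldol carbinol 21 (not isolated)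
Conditions: Et3N (0.5 equiv), CH2Cl2, 0 °C to rt; then TFA, rt
Reagents that add atoms: none
Why: Triethylamine reversibly forms the ammonium enolates of the enolised triketo ester, the C2 carbon (between the aryl ester and the C3 carbonyl) adds to the C7 ketone to make the ring A C1–C6 bond as carbinol 21, and acid then eliminates water so that the C3 and C5 carbonyls enolise to the two phenols. The closest known reaction is the biomimetic aldol aromatisation of 3,5,7-trioxoalkanoate esters obtained by trapping acylketenes from diketo-dioxinones, the laboratory counterpart of the tetraketide fold that leads to olivetolic acid. The single ring closes in the 6-(enolendo)-exo-trig mode, and the two sp3 centres of 21 are lost on aromatisation, so no stereocentre has to be controlled. The step needs C2-to-C7 aldol closure to win over C6-to-C1 Claisen closure, over lactonisation of the C5 enol oxygen onto C1 and over E1cB loss of the ring B aryloxide, all of which would expel phenol 10. A substoichiometric, non-nucleophilic amine in an aprotic solvent avoids alkoxide and transesterification, the two ortho benzyloxy groups of ring B shield the ester carbonyl C1 whereas the C7 ketone is unhindered, and the irreversible dehydration drains the reversible aldol equilibrium towards the arene. Ring B has no free hydroxyl, so the new depside ester cannot migrate.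

Step 12
Reactants: 22 benzyl 2,4-bis(benzyloxy)-3-[(2,4-dihydroxy-6-pentylbenzoyl)oxy]-6-propylbenzoate
Product: 23 benzyl 2,4-bis(benzyloxy)-3-[(2,4-dimethoxy-6-pentylbenzoyl)oxy]-6-propylbenzoate
Conditions: MeI (6 equiv), K2CO3 (4 equiv), DMF, rt to 40 °C
Reagents that add atoms: iodomethane, CI
Why: Williamson O-methylation with excess iodomethane should etherify both ring A phenols, including the hydrogen-bonded C2 hydroxyl, while anhydrous carbonate leaves the hindered aryl ester and the benzyl ester intact.

Step 13
Reactants: 23 benzyl 2,4-bis(benzyloxy)-3-[(2,4-dimethoxy-6-pentylbenzoyl)oxy]-6-propylbenzoate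
Product: 24 2,4-dihydroxy-3-[(2,4-dimethoxy-6-pentylbenzoyl)oxy]-6-propylbenzoic acid
Conditions: H2 (1 atm), 10% Pd/C, EtOAc, rt; neutral work-up without heating
Reagents that add atoms: none
Why: Catalytic hydrogenolysis should cleave the two benzyl ethers and the benzyl ester in one neutral operation that spares the methyl ethers and the depside ester and avoids acyl migration or decarboxylation of the salicylic acid.

**Compound list**

1 | 5-propylbenzene-1,3-diol (5-propylresorcinol) | CCCc1cc(O)cc(O)c1 | starting material
2 | 1,3-bis(benzyloxy)-5-propylbenzene | CCCc1cc(OCc2ccccc2)cc(OCc2ccccc2)c1 | intermediate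
3 | [2,6-bis(benzyloxy)-4-propylphenyl]lithium (not isolated) | CCCc1cc(OCc2ccccc2)c([Li])c(OCc2ccccc2)c1 | intermediate
4 | lithium [2,6-bis(benzyloxy)-4-propylphenyl]trimethoxyborate (not isolated) | [Li+].CCCc1cc(OCc2ccccc2)c([B-](OC)(OC)OC)c(OCc2ccccc2)c1 | intermediate
5 | 2,6-bis(benzyloxy)-4-propylphenol | CCCc1cc(OCc2ccccc2)c(O)c(OCc2ccccc2)c1 | intermediate
6 | 1,3-bis(benzyloxy)-2-(methoxymethoxy)-5-propylbenzene | CCCc1cc(OCc2ccccc2)c(OCOC)c(OCc2ccccc2)c1 | intermediate
7 | 1,3-bis(benzyloxy)-4-bromo-2-(methoxymethoxy)-5-propylbenzene | CCCc1cc(OCc2ccccc2)c(OCOC)c(OCc2ccccc2)c1Br | intermediate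
8 | [2,4-bis(benzyloxy)-3-(methoxymethoxy)-6-propylphenyl]lithium (not isolated) | CCCc1cc(OCc2ccccc2)c(OCOC)c(OCc2ccccc2)c1[Li] | intermediate
9 | benzyl 2,4-bis(benzyloxy)-3-(methoxymethoxy)-6-propylbenzoate | CCCc1cc(OCc2ccccc2)c(OCOC)c(OCc2ccccc2)c1C(=O)OCc1ccccc1 | intermediate
10 | benzyl 2,4-bis(benzyloxy)-3-hydroxy-6-propylbenzoate | CCCc1cc(OCc2ccccc2)c(O)c(OCc2ccccc2)c1C(=O)OCc1ccccc1 | intermediate
11 | hexanoyl chloride | CCCCCC(Cl)=O | starting material
12 | N-methoxy-N-methylhexanamide | CCCCCC(=O)N(C)OC | intermediate
13 | 2,2,6-trimethyl-4H-1,3-dioxin-4-one | CC1=CC(=O)OC(C)(C)O1 | starting material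
14 | acetyl chloride | CC(Cl)=O | starting material
15 | lithium 2,2-dimethyl-6-methylidene-6H-1,3-dioxin-4-olate (lithium dienolate, not isolated) | [Li+].C=C1C=C([O-])OC(C)(C)O1 | intermediate
16 | 2,2-dimethyl-6-(2-oxopropyl)-4H-1,3-dioxin-4-one | CC(=O)CC1=CC(=O)OC(C)(C)O1 | intermediate
17 | dilithium dianion of 16 (not isolated) | [Li+].[Li+].C=C([O-])C=C1C=C([O-])OC(C)(C)O1 | intermediate
18 | 6-(2,4-dioxononyl)-2,2-dimethyl-4H-1,3-dioxin-4-one | CCCCCC(=O)CC(=O)CC1=CC(=O)OC(C)(C)O1 | intermediate
19 | 3,5,7-trioxododec-1-en-1-one (acylketene, not isolated) | CCCCCC(=O)CC(=O)CC(=O)C=C=O | intermediate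
20 | benzyl 2,4-bis(benzyloxy)-6-propyl-3-[(3,5,7-trioxododecanoyl)oxy]benzoate | CCCCCC(=O)CC(=O)CC(=O)CC(=O)Oc1c(OCc2ccccc2)cc(CCC)c(C(=O)OCc2ccccc2)c1OCc1ccccc1 | intermediate
21 | benzyl 2,4-bis(benzyloxy)-3-[(6-hydroxy-2,4-dioxo-6-pentylcyclohexane-1-carbonyl)oxy]-6-propylbenzoate (aldol carbinol, transient diastereomer mixture, not isolated) | CCCCCC1(O)CC(=O)CC(=O)C1C(=O)Oc1c(OCc2ccccc2)cc(CCC)c(C(=O)OCc2ccccc2)c1OCc1ccccc1 | intermediate
22 | benzyl 2,4-bis(benzyloxy)-3-[(2,4-dihydroxy-6-pentylbenzoyl)oxy]-6-propylbenzoate | CCCCCc1cc(O)cc(O)c1C(=O)Oc1c(OCc2ccccc2)cc(CCC)c(C(=O)OCc2ccccc2)c1OCc1ccccc1 | intermediate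
23 | benzyl 2,4-bis(benzyloxy)-3-[(2,4-dimethoxy-6-pentylbenzoyl)oxy]-6-propylbenzoate | CCCCCc1cc(OC)cc(OC)c1C(=O)Oc1c(OCc2ccccc2)cc(CCC)c(C(=O)OCc2ccccc2)c1OCc1ccccc1 | intermediate
24 | 2,4-dihydroxy-3-[(2,4-dimethoxy-6-pentylbenzoyl)oxy]-6-propylbenzoic acid | CCCCCc1cc(OC)cc(OC)c1C(=O)Oc1c(O)cc(CCC)c(C(=O)O)c1O | target

**Step count**

Total: 13 steps. Longest linear sequence: 10 steps (steps 1–6, then 10–13); the chain branch contributes steps 7–9.

**Steps most likely to fail**

Step 11. The aryl ester is an activated acyl donor, so the enolised chain may lactonise through the C5 enol oxygen, close by Claisen attack of C6 on C1, or fragment by E1cB back to the ketene; each path expels the ring B phenol instead of forming the arene. The fallback sets out from 18 and comes back at 23. The same C–C bond would be closed while the carboxyl is still locked in the dioxinone, where no leaving group can be expelled: triethylamine in dichloromethane followed by acid should convert 18 into 7-hydroxy-2,2-dimethyl-5-pentyl-4H-1,3-benzodioxin-4-one F1. Methylation with iodomethane and potassium carbonate would give 7-methoxy-2,2-dimethyl-5-pentyl-4H-1,3-benzodioxin-4-one F2. The sodium phenoxide of 10 (sodium hydride, THF–DMF) would then open the acetonide lactone with loss of acetone, giving benzyl 2,4-bis(benzyloxy)-3-[(2-hydroxy-4-methoxy-6-pentylbenzoyl)oxy]-6-propylbenzoate F3. Its liberated ring A phenoxide would be methylated in the same flask with iodomethane to reach 23.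

Step 10. Addition of the hindered, hydrogen-bonded phenol to the acylketene may be too slow, so that intramolecular capture by the C5 enol oxygen (pyranone formation) or ketene dimerisation consumes the chain. The fallback sets out from 18 and comes back at 23. Thermolysis of 18 with benzyl alcohol in toluene would give benzyl 3,5,7-trioxododecanoate F4. Aldol aromatisation (caesium carbonate in THF, then hydrochloric acid) would give benzyl 2,4-dihydroxy-6-pentylbenzoate F5. Methylation would give benzyl 2,4-dimethoxy-6-pentylbenzoate F6, and hydrogenolysis would give 2,4-dimethoxy-6-pentylbenzoic acid F7. The acid and phenol 10 would then be condensed with trifluoroacetic anhydride in toluene at room temperature, the mixed-anhydride method used for hindered depside esters, to give 23.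

Step 2. Butyllithium may deprotonate a benzylic OCH2 group in competition with the ring position, leading to Wittig rearrangement and incomplete ring lithiation. The fallback sets out from 1 and comes back at 3. Iodination of 1 with iodine and sodium hydrogencarbonate in water, which under kinetic control attacks the position between the two hydroxyls of resorcinols, would give 2-iodo-5-propylbenzene-1,3-diol F8. Benzylation would give 1,3-bis(benzyloxy)-2-iodo-5-propylbenzene F9. Iodine–lithium exchange with n-butyllithium at −78 °C, far faster than any deprotonation, would deliver aryllithium 3, which is borylated and oxidised as in step 2.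

**Further compounds**

F1 | step 11 | 7-hydroxy-2,2-dimethyl-5-pentyl-4H-1,3-benzodioxin-4-one | CCCCCc1cc(O)cc2OC(C)(C)OC(=O)c12
F2 | step 11 | 7-methoxy-2,2-dimethyl-5-pentyl-4H-1,3-benzodioxin-4-one | CCCCCc1cc(OC)cc2OC(C)(C)OC(=O)c12
F3 | step 11 | benzyl 2,4-bis(benzyloxy)-3-[(2-hydroxy-4-methoxy-6-pentylbenzoyl)oxy]-6-propylbenzoate | CCCCCc1cc(OC)cc(O)c1C(=O)Oc1c(OCc2ccccc2)cc(CCC)c(C(=O)OCc2ccccc2)c1OCc1ccccc1
F4 | step 10 | benzyl 3,5,7-trioxododecanoate | CCCCCC(=O)CC(=O)CC(=O)CC(=O)OCc1ccccc1
F5 | step 10 | benzyl 2,4-dihydroxy-6-pentylbenzoate | CCCCCc1cc(O)cc(O)c1C(=O)OCc1ccccc1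
F6 | step 10 | benzyl 2,4-dimethoxy-6-pentylbenzoate | CCCCCc1cc(OC)cc(OC)c1C(=O)OCc1ccccc1
F7 | step 10 | 2,4-dimethoxy-6-pentylbenzoic acid | CCCCCc1cc(OC)cc(OC)c1C(=O)O
F8 | step 2 | 2-iodo-5-propylbenzene-1,3-diol | CCCc1cc(O)c(I)c(O)c1
F9 | step 2 | 1,3-bis(benzyloxy)-2-iodo-5-propylbenzene | CCCc1cc(OCc2ccccc2)c(I)c(OCc2ccccc2)c1
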